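**Retrosynthetic overview**
1. Target 16 ← desilylation of the 2-O-TBS bis-angelate 15 ← double angeloylation of epoxy triol 13 with two molecules of angelic acid 14 ← hydroxyl-directed epoxidation and 1,3-anti reduction of bicyclic hydroxy ketone 11.
2. Both carbocycles of 11 are closed in one flask from the acyclic, oxidised farnesane 9, in the order of the presumed cyclase pathway (farnesyl C1→C7 to the cycloheptenyl stage, then C6→C10). The polarity is reversed: a ketyl-type radical and then an enolate stand in for the two cations. Seven-membered ring first, five-membered ring second.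
3. 9 ← vinylogous aldol (C4–C5) and oxidation ← enal 5 ← asymmetric boron aldol (C8–C9) of 3-methylbutan-2-one with (E)-4,4-dimethoxy-2-methylbut-2-enal.

Notation: acyclic compounds carry farnesane numbering (C1 = aldehyde carbon; farnesane C1, C5, C6, C7, C8, C10 become daucane C10, C6, C5, C1, C2, C4). Bicyclic compounds carry daucane numbering, α means the face of the angular 15-methyl, and the absolute configuration is that of the SMILES.
Assumption: (E)-4,4-dimethoxy-2-methylbut-2-enal (the carotenoid C5 building block) is bought.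

**Route**

Step 1
Reactants: 1 (E)-4,4-dimethoxy-2-methylbut-2-enal; 2 3-methylbutan-2-one
Product: 3 (S,E)-5-hydroxy-8,8-dimethoxy-2,6-dimethyloct-6-en-3-one
Conditions: (+)-Ipc2BCl, Et3N, Et2O, 0 °C; then 1, −78 → −20 °C; H2O2, pH 7 buffer, MeOH
Reagents that add atoms: none
Why: Paterson boron aldol: the reagent enolises the ketone only on the methyl side, and the chiral enol borinate adds to the si face of the enal carbonyl through a cyclic transition state, which sets farnesane C8 as S; the acetal is inert.

Step 2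
Reactants: 3 (S,E)-5-hydroxy-8,8-dimethoxy-2,6-dimethyloct-6-en-3-one
Product: 4 (S,E)-5-(tert-butyldimethylsilyloxy)-8,8-dimethoxy-2,6-dimethyloct-6-en-3-one
Conditions: TBSCl, imidazole, DMF, rt
Reagents that add atoms: tert-butyldimethylsilyl chloride, CC(C)(C)[Si](C)(C)Cl
Why: Standard silyl ether formation at the secondary allylic hydroxyl; the bulky, non-chelating silyl group later steers the ring closure and stays on until the last step.

Step 3
Reactants: 4 (S,E)-5-(tert-butyldimethylsilyloxy)-8,8-dimethoxy-2,6-dimethyloct-6-en-3-one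
Product: 5 (S,E)-4-(tert-butyldimethylsilyloxy)-3,7-dimethyl-6-oxooct-2-enal
Conditions: pyridinium p-toluenesulfonate (0.1 equiv), acetone–H2O 10:1, rt
Reagents that add atoms: water, O
Why: Acid-catalysed acetal hydrolysis of the conjugated dimethyl acetal is much faster than cleavage of the secondary silyl ether, and the E geometry is kept.

Step 4
Reactants: 6 3-methylbut-2-enal
Product: 7 (E)-trimethyl(3-methylbuta-1,3-dienyloxy)silane
Conditions: TMSCl, Et3N, ZnCl2 (cat.), benzene, 60 °C
Reagents that add atoms: chlorotrimethylsilane, C[Si](C)(C)Cl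
Why: Soft enolisation (γ-deprotonation) of the enal gives the conjugated silyl dienol ether, the usual donor for vinylogous Mukaiyama aldol reactions.

Step 5
Reactants: 5 (S,E)-4-(tert-butyldimethylsilyloxy)-3,7-dimethyl-6-oxooct-2-enal; 7 (E)-trimethyl(3-methylbuta-1,3-dienyloxy)silane
Product: 8 (2E,6E,8S)-8-(tert-butyldimethylsilyloxy)-5-hydroxy-3,7,11-trimethyl-10-oxododeca-2,6-dienal (both C5 epimers)
Conditions: BF3·OEt2 (1.1 equiv), CH2Cl2, −78 °C; aq. NaHCO3
Reagents that add atoms: none
Why: Vinylogous Mukaiyama aldol: the γ-carbon of the dienol ether adds 1,2 to the activated enal (the ketone is far less electrophilic), which forms C4–C5 and regenerates an E-enal; the new C5 carbinol centre is not controlled and is erased in step 6.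

Step 6
Reactants: 8 (2E,6E,8S)-8-(tert-butyldimethylsilyloxy)-5-hydroxy-3,7,11-trimethyl-10-oxododeca-2,6-dienal
Product: 9 (2E,6E,8S)-8-(tert-butyldimethylsilyloxy)-3,7,11-trimethyl-5,10-dioxododeca-2,6-dienal
Conditions: MnO2 (activated, excess), CH2Cl2, rt; used at once
Reagents that add atoms: none
Why: Allylic alcohol oxidation with MnO2 is neutral and selective, so the C5 carbinol becomes the enone without touching the enal or the acidic C4 methylene.

Step 7
Reactants: 9 (2E,6E,8S)-8-(tert-butyldimethylsilyloxy)-3,7,11-trimethyl-5,10-dioxododeca-2,6-dienal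
Product: 11 2β-(tert-butyldimethylsilyloxy)-4β,10α-dihydroxydauc-8-en-6-one, via cycloheptadienyl samarium enolate 10 (not isolated)
Conditions: SmI2 (2.5 equiv), t-BuOH (2 equiv), THF, −78 → 0 °C, 0.005 M, slow addition of 9; aq. NH4Cl
Reagents that add atoms: none
Why: Proposed new method: one-electron reduction of the enal gives an O-samarium allyl (ketyl-type) radical that can rotate about C2–C3 and adds through its carbinol carbon to the enone β-carbon in a polarity-matched 7-endo closure (C1–C7; attack through C3 would be a 5-endo closure joining two fully substituted carbons), a second electron turns the α-keto radical into the trivalent samarium enolate 10, and this closes the cyclopentane by chelated aldol addition to the isopropyl ketone (C6–C10); the C8 silyloxy group stands anti to the forming bond with H8 turned into the closing ring (sets C7), the bulky O–Sm group and the C8 branch both sit pseudo-equatorial (carbinol oxygen cis to the 7-methyl), the two-atom tether forces the cis ring fusion, and the samarium-bridged chair places the new tertiary OH anti to H6; closest known reaction type: SmI2 ketyl–olefin cyclisation/aldol cascades and 8-endo ketyl–olefin cyclisations.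

Step 8
Reactants: 11 2β-(tert-butyldimethylsilyloxy)-4β,10α-dihydroxydauc-8-en-6-one
Product: 12 2β-(tert-butyldimethylsilyloxy)dauc-8-ene-4β,6α,10α-triol
Conditions: Me4NBH(OAc)3, MeCN–AcOH 1:1, −25 °C
Reagents that add atoms: none
Why: Evans–Saksena reduction: the tertiary 4β-hydroxyl binds boron and delivers hydride intramolecularly to the β-face of the 6-ketone, giving the 1,3-anti diol (6α-OH); the β,γ-olefin is untouched.

Step 9
Reactants: 12 2β-(tert-butyldimethylsilyloxy)dauc-8-ene-4β,6α,10α-triol
Product: 13 2β-(tert-butyldimethylsilyloxy)-8α,9α-epoxydaucane-4β,6α,10α-triol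
Conditions: VO(acac)2 (5 mol %), t-BuOOH, CH2Cl2, 0 °C → rt
Reagents that add atoms: tert-butyl hydroperoxide, CC(C)(C)OO
Why: Vanadium-catalysed hydroxyl-directed epoxidation: the allylic 10α-OH (helped by the homoallylic 6α-OH) binds the vanadium peroxide and delivers oxygen to the α-face, so the epoxide is syn to both carbinol oxygens.

Step 10
Reactants: 13 2β-(tert-butyldimethylsilyloxy)-8α,9α-epoxydaucane-4β,6α,10α-triol; 14 angelic acid (first of the two molecules built in)
Product: 15 2β-(tert-butyldimethylsilyloxy)-8α,9α-epoxy-4β-hydroxydaucane-6α,10α-diyl bis[(Z)-2-methylbut-2-enoate]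
Conditions: 14 (5 equiv), 2,4,6-trichlorobenzoyl chloride (5 equiv), Et3N (10 equiv), toluene, rt; then 13 (1 equiv), toluene, 75 °C
Reagents that add atoms: angelic acid (second molecule of 14), C/C=C(/C)C(=O)O
Why: Yamaguchi-type esterification through the mixed trichlorobenzoic anhydride, run without 4-(dimethylamino)pyridine and with the activated acid in excess, puts one angeloyl group on each of the two secondary hydroxyls (two molecules of 14 per molecule of 13) while keeping the Z geometry; the tertiary 4-OH and the silylated 2-OH do not react.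

Step 11
Reactants: 15 2β-(tert-butyldimethylsilyloxy)-8α,9α-epoxy-4β-hydroxydaucane-6α,10α-diyl bis[(Z)-2-methylbut-2-enoate]
Product: 16 (1R,2S,4S,5R,6R,8S,9R,10R)-8,9-epoxy-2,4-dihydroxydaucane-6,10-diyl bis[(Z)-2-methylbut-2-enoate]
Conditions: HF·pyridine, pyridine, THF, 0 °C → rt
Reagents that add atoms: none
Why: Fluoride-mediated desilylation under buffered, mildly acidic conditions removes the silyl ether without base-induced acyl migration and is mild enough for the epoxide and the Z-enoates.

**Compound list**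
1 | (E)-4,4-dimethoxy-2-methylbut-2-enal | COC(OC)/C=C(\C)C=O | starting material
2 | 3-methylbutan-2-one | CC(C)C(C)=O | starting material
3 | (S,E)-5-hydroxy-8,8-dimethoxy-2,6-dimethyloct-6-en-3-one | COC(OC)/C=C(\C)[C@@H](O)CC(=O)C(C)C | intermediate
4 | (S,E)-5-(tert-butyldimethylsilyloxy)-8,8-dimethoxy-2,6-dimethyloct-6-en-3-one | COC(OC)/C=C(\C)[C@@H](O[Si](C)(C)C(C)(C)C)CC(=O)C(C)C | intermediate
5 | (S,E)-4-(tert-butyldimethylsilyloxy)-3,7-dimethyl-6-oxooct-2-enal | O=C/C=C(\C)[C@@H](O[Si](C)(C)C(C)(C)C)CC(=O)C(C)C | intermediate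
6 | 3-methylbut-2-enal | CC(C)=CC=O | starting material
7 | (E)-trimethyl(3-methylbuta-1,3-dienyloxy)silane | C=C(C)/C=C/O[Si](C)(C)C | intermediate
8 | (2E,6E,8S)-8-(tert-butyldimethylsilyloxy)-5-hydroxy-3,7,11-trimethyl-10-oxododeca-2,6-dienal, both C5 epimers | O=C/C=C(\C)CC(O)/C=C(\C)[C@@H](O[Si](C)(C)C(C)(C)C)CC(=O)C(C)C | intermediate
9 | (2E,6E,8S)-8-(tert-butyldimethylsilyloxy)-3,7,11-trimethyl-5,10-dioxododeca-2,6-dienal | O=C/C=C(\C)CC(=O)/C=C(\C)[C@@H](O[Si](C)(C)C(C)(C)C)CC(=O)C(C)C | intermediate
10 | cycloheptadienyl samarium enolate (trivalent samarium enolate and alkoxide; C1–C7 closed, cyclopentane still open) | CC(C)C(=O)C[C@H](O[Si](C)(C)C(C)(C)C)[C@@]1(C)C=C(O[Sm](I)I)CC(C)=C[C@@H]1O[Sm](I)I | intermediate (not isolated)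
11 | 2β-(tert-butyldimethylsilyloxy)-4β,10α-dihydroxydauc-8-en-6-one (cis-fused, 5α-H) | O=C1CC(C)=C[C@H](O)[C@@]2(C)[C@@H](O[Si](C)(C)C(C)(C)C)C[C@](O)(C(C)C)[C@@H]12 | intermediate
12 | 2β-(tert-butyldimethylsilyloxy)dauc-8-ene-4β,6α,10α-triol | O[C@@H]1CC(C)=C[C@H](O)[C@@]2(C)[C@@H](O[Si](C)(C)C(C)(C)C)C[C@](O)(C(C)C)[C@@H]12 | intermediate
13 | 2β-(tert-butyldimethylsilyloxy)-8α,9α-epoxydaucane-4β,6α,10α-triol | O[C@@H]1C[C@]2(C)O[C@@H]2[C@H](O)[C@@]2(C)[C@@H](O[Si](C)(C)C(C)(C)C)C[C@](O)(C(C)C)[C@@H]12 | intermediate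
14 | angelic acid, (Z)-2-methylbut-2-enoic acid | C/C=C(/C)C(=O)O | starting material
15 | 2β-(tert-butyldimethylsilyloxy)-8α,9α-epoxy-4β-hydroxydaucane-6α,10α-diyl bis[(Z)-2-methylbut-2-enoate] | C/C=C(/C)C(=O)O[C@@H]1C[C@]2(C)O[C@@H]2[C@H](OC(=O)/C(C)=C\C)[C@@]2(C)[C@@H](O[Si](C)(C)C(C)(C)C)C[C@](O)(C(C)C)[C@@H]12 | intermediate
16 | (1R,2S,4S,5R,6R,8S,9R,10R)-8,9-epoxy-2,4-dihydroxydaucane-6,10-diyl bis[(Z)-2-methylbut-2-enoate] | C/C=C(/C)C(=O)O[C@@H]1C[C@]2(C)O[C@@H]2[C@H](OC(=O)/C(C)=C\C)[C@@]2(C)[C@@H](O)C[C@](O)(C(C)C)[C@@H]12 | target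

**Step count**
Total: 11 steps. Longest linear sequence: 10 steps (steps 1, 2, 3, 5, 6, 7, 8, 9, 10, 11).

**Three steps most likely to fail**

Step 7 (reductive bicyclisation). It is untested: the ketyl carbon may instead couple 1,2 with the C5 carbonyl (five-membered pinacol), the enone may simply be reduced, or the quaternary centre may form with the wrong sense relative to C8. Compound 9 is also sensitive at its doubly activated C4 methylene.

Step 10 (double angeloylation). The 10-hydroxyl is neopentylic, the epoxy alcohol must survive warm acid anhydride, and angelates drift to tiglates. The fallback sets out from 13 and comes back at 15. It builds the Z-olefins after the ester bonds are in place. Both hydroxyls are acylated with 2-[bis(2,2,2-trifluoroethoxy)phosphoryl]propanoic acid (2.5 equiv, N,N'-dicyclohexylcarbodiimide, 4-(dimethylamino)pyridine, CH2Cl2, 0 °C) to give the bis(phosphonopropanoate) F1. Still–Gennari olefination of both phosphonates with acetaldehyde (excess, KN(SiMe3)2, 18-crown-6, THF, −78 °C) then gives 15 with both (Z)-2-methylbut-2-enoates.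

Step 11 (late desilylation). The silyl ether is hindered, and forcing it risks a 10→2 acyl shift or opening of the epoxide. The fallback sets out from 13 and comes back at 16. It removes the silyl group before any ester is present. HF·pyridine on 13 gives 8α,9α-epoxydaucane-2β,4β,6α,10α-tetraol F2. Phenylboronic acid (toluene, MgSO4, rt) ties the cis-2,4-diol as the cyclic 2,4-O-phenylboronate F3. Angeloylation with two molecules of 14 under the conditions of step 10 gives the boronate bis-angelate F4. Exchange with pinacol in wet THF releases 16.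

**Further compounds**
F1 | step 10 | 2β-(tert-butyldimethylsilyloxy)-8α,9α-epoxy-4β-hydroxydaucane-6α,10α-diyl bis{2-[bis(2,2,2-trifluoroethoxy)phosphoryl]propanoate} | CC(C(=O)O[C@@H]1C[C@]2(C)O[C@@H]2[C@H](OC(=O)C(C)P(=O)(OCC(F)(F)F)OCC(F)(F)F)[C@@]2(C)[C@@H](O[Si](C)(C)C(C)(C)C)C[C@](O)(C(C)C)[C@@H]12)P(=O)(OCC(F)(F)F)OCC(F)(F)F
F2 | step 11 | 8α,9α-epoxydaucane-2β,4β,6α,10α-tetraol | O[C@@H]1C[C@]2(C)O[C@@H]2[C@H](O)[C@@]2(C)[C@@H](O)C[C@](O)(C(C)C)[C@@H]12
F3 | step 11 | 8α,9α-epoxydaucane-2β,4β,6α,10α-tetraol 2,4-O-phenylboronate | O[C@@H]1C[C@]2(C)O[C@@H]2[C@H](O)[C@@]2(C)[C@@H]3C[C@](OB(c4ccccc4)O3)(C(C)C)[C@@H]12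
F4 | step 11 | 2,4-O-phenylboronate of 8α,9α-epoxy-2β,4β-dihydroxydaucane-6α,10α-diyl bis[(Z)-2-methylbut-2-enoate] | C/C=C(/C)C(=O)O[C@@H]1C[C@]2(C)O[C@@H]2[C@H](OC(=O)/C(C)=C\C)[C@@]2(C)[C@@H]3C[C@](OB(c4ccccc4)O3)(C(C)C)[C@@H]12
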